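The target is disconnected at C1–C10 (ring A) and C8–C9 (ring B) together. The precursor is the open-chain keto-aldehyde 13, which already carries C4, C5 and C13, set by a rhodium-catalysed conjugate addition and two lactone alkylations on a citronellic acid-derived chain. One acyl-radical cascade zips it up: the C8 acyl radical closes ring B on C9, and the tertiary C10 radical so formed closes ring A on C1 of a vinyl ketone. This creates the quaternary C10 and the trans ring fusion. The step exploits C10, the methyl-bearing fusion carbon of rings A and B, sitting 1,3 to C8 (a ketone behind the exocyclic methylene) and 1,4 to the removable C3 carbonyl.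

Key step: step 10

Remark: atom labels follow labdane numbering (ring A = C1–C5 and C10; ring B = C5–C10; C17 = exocyclic CH2 on C8; C18 = CH2O on C4; C19 = CH3 on C4; C20 = CH3 on C10; side chain C11–C16, C15 the acid); the enol ether in 11 and 12 is an E/Z mixture that converges in step 9 (E isomer drawn).

Step 1
Reactants: 1 (S)-citronellic acid
Product: 2 tert-butyl (S)-citronellate
Conditions: Boc2O, DMAP (cat.), t-BuOH, 30 °C
Reagents that add atoms: di-tert-butyl dicarbonate, CC(C)(C)OC(=O)OC(=O)OC(C)(C)C
Why: DMAP-catalysed esterification through the mixed carbonic anhydride gives a tert-butyl ester that should be inert to the later amide bases, aluminium amide and Grignard reagent; C13 from the chiral pool is untouched.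

Step 2
Reactants: 2 tert-butyl (S)-citronellate; 3 isopropenylboronic acid pinacol ester
Product: 4 trisubstituted alkenylboronate
Conditions: second-generation Hoveyda–Grubbs catalyst RuCl2(H2IMes)(=CH-C6H4-2-OiPr) (5 mol%), 3 (3 equiv), CH2Cl2, 40 °C
Reagents that add atoms: none
Why: Olefin cross-metathesis in which the prenyl-type alkene of 2 sheds 2-methylpropene and the 1,1-disubstituted vinylboronate cannot homodimerise, so the alkenylboronate should form with boron trans to the chain (thermodynamic control); no stereocentre is made.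

Step 3
Reactants: 4 trisubstituted alkenylboronate; 5 5,6-dihydro-2H-pyran-2-one
Product: 6 (4R)-4-alkenyl δ-lactone
Conditions: [Rh(cod)Cl]2 (2.5 mol%), (R)-BINAP (6 mol%), K3PO4, 1,4-dioxane/H2O (10:1), 60 °C; then 1 M HCl
Reagents that add atoms: none
Why: Hayashi–Miyaura rhodium-catalysed asymmetric 1,4-addition (transmetalation, enantioface-selective carbometalation, protonolysis) sets C5 under catalyst control, the (R)-BINAP complex being chosen by analogy with the 3-substituted cyclohexanone series to give the (4R)-lactone.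

Step 4
Reactants: 6 (4R)-4-alkenyl δ-lactone
Product: 7 trans-3-(PMB-oxymethyl) lactone
Conditions: LiN(SiMe3)2 (1.1 equiv), THF, −78 °C; PMBOCH2Cl, −78 to −40 °C
Reagents that add atoms: 4-methoxybenzyl chloromethyl ether, COc1ccc(COCCl)cc1
Why: Lactone enolate alkylation: the lactone, far more acidic than the tert-butyl ester, is deprotonated selectively and the α-chloro ether should enter trans to the C5 alkenyl group (1,2-induction on the six-membered enolate), installing C18.

Step 5
Reactants: 7 trans-3-(PMB-oxymethyl) lactone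
Product: 8 lactone with quaternary C4
Conditions: LiN(SiMe3)2 (1.2 equiv), THF, −78 °C; MeI, −78 °C
Reagents that add atoms: iodomethane, CI
Why: Second enolate alkylation: MeI should again approach the planar enolate anti to the C5 alkenyl group, so C19 ends trans and C18 cis to it, which is the target configuration of the quaternary C4.

Step 6
Reactants: 8 lactone with quaternary C4
Product: 9 hydroxy Weinreb amide
Conditions: MeNH(OMe)·HCl, AlMe3, CH2Cl2, 0 °C to rt
Reagents that add atoms: N,O-dimethylhydroxylamine hydrochloride, CNOC.Cl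
Why: Weinreb aminolysis of the lactone by the aluminium amide opens the ring to the C3 N-methoxy-N-methylamide and frees the C7 alcohol while the hindered tert-butyl ester should survive; no stereocentre is affected.

Step 7
Reactants: 9 hydroxy Weinreb amide
Product: 10 C7 aldehyde
Conditions: Dess–Martin periodinane, NaHCO3, CH2Cl2, 0 °C to rt
Reagents that add atoms: none
Why: Dess–Martin oxidation converts the primary C7 alcohol to the aldehyde under buffered, non-epimerising conditions before the hydroxy amide can re-lactonise.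

Step 8
Reactants: 10 C7 aldehyde
Product: 11 methyl enol ether
Conditions: Ph3P(CH2OMe)Cl, KN(SiMe3)2, THF, −78 to 0 °C
Reagents that add atoms: (methoxymethyl)triphenylphosphonium chloride, COC[P+](c1ccccc1)(c1ccccc1)c1ccccc1.[Cl-]
Why: Wittig methoxymethylenation adds the missing carbon C8 as a masked aldehyde that survives the Grignard step; amide and ester are inert to the ylide.

Step 9
Reactants: 11 methyl enol ether
Product: 13 vinyl ketone aldehyde, via enol-ether vinyl ketone 12 (not isolated)
Conditions: CH2=CHMgBr, THF, −20 to 0 °C; then 1 M H2SO4 (aq.), THF, rt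
Reagents that add atoms: vinylmagnesium bromide, C=C[Mg]Br; water, O
Why: Weinreb ketone synthesis (the chelated tetrahedral intermediate stops at the ketone) installs C1 and C2 as the vinyl ketone, and the acidic quench hydrolyses the enol ether to the C8 aldehyde in the same operation.

Step 10
Reactants: 13 vinyl ketone aldehyde
Product: 14 trans-decalin 3,8-dione
Conditions: t-C12H25SH (0.3 equiv), 1,1′-azobis(cyclohexanecarbonitrile) (0.2 equiv, in portions), PhCl (0.01 M), 100 °C
Reagents that add atoms: none
Why: A thiyl radical abstracts the aldehyde hydrogen of 13 (polarity-reversal catalysis) and the C8 acyl radical adds to C9 of the (E)-trisubstituted alkene, closing ring B as a cyclohexanone and leaving a tertiary radical at C10; this radical adds to the terminal C1 of the vinyl ketone (Giese addition), closing ring A by the C1–C10 bond and creating the quaternary C10, and the C2 α-keto radical is quenched by the thiol. The closest known reaction types are acyl-radical polyene cascades started from acyl selenides, the thiol-catalysed cyclisation of alkenals and the intramolecular Giese reaction. Both rings close in the 6-endo-trig mode through chair-like transition states. C9 is set by the (E) alkene geometry (side chain equatorial) and stays correctable because it is α to the C8 ketone; C10 is set by the existing C5 stereocentre, whose bulky C4 substituent sits equatorial on the chair of ring B so that the new C10–C1 bond should form equatorially and the methyl group end axial, the trans fusion known from radical polyene cyclisations. The step needs 6-endo over 5-exo closure at the alkene (secured by the methyl group on the internal carbon C10), attack at C1 rather than C2 (secured by the polarity match of the tertiary radical with the enone β-carbon) and trans over cis fusion (secured by the equatorial C4 tether); the trans fusion is the least certain of these, because the axial C19 and C20 methyl groups meet in the transition state.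

Step 11
Reactants: 14 trans-decalin 3,8-dione
Product: 15 8(17)-methylidene 3-ketone
Conditions: Ph3PCH3Br, KOtBu (1.3 equiv each), THF, 0 °C to rt
Reagents that add atoms: methyltriphenylphosphonium bromide, C[P+](c1ccccc1)(c1ccccc1)c1ccccc1.[Br-]
Why: Wittig methylenation should go to the C8 ketone because the C3 ketone is flanked by the quaternary C4 and reacts much more slowly; the basic medium also lets C9 settle in the equatorial configuration before olefination.

Step 12
Reactants: 15 8(17)-methylidene 3-ketone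
Product: 17 C3-deoxygenated PMB ether, via C3 tosylhydrazone 16 (not isolated)
Conditions: TsNHNH2, EtOH, 80 °C; then catecholborane, CHCl3, 0 °C; NaOAc·3H2O, 60 °C
Reagents that add atoms: 4-methylbenzenesulfonohydrazide, Cc1ccc(cc1)S(=O)(=O)NN (its atoms reside in 16 only and leave again as N2 and sulfinate)
Why: Caglioti-type reductive deoxygenation (hydride addition to the tosylhydrazone, loss of sulfinate, collapse of the diazene with loss of N2) turns C3 into CH2 under conditions that should leave the exocyclic alkene, the ether and the ester untouched.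

Step 13
Reactants: 17 C3-deoxygenated PMB ether
Product: 18 C18 alcohol
Conditions: DDQ, CH2Cl2/pH 7 buffer (10:1), 0 °C
Reagents that add atoms: none
Why: Oxidative PMB cleavage by DDQ (hydride abstraction at the electron-rich benzylic position, hydrolysis of the oxocarbenium ion) frees the neopentyl C18 alcohol without acid.

Step 14
Reactants: 18 C18 alcohol
Product: 19 malonic half-ester
Conditions: Meldrum's acid, toluene, 100 °C
Reagents that add atoms: 2,2-dimethyl-1,3-dioxane-4,6-dione, CC1(C)OC(=O)CC(=O)O1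
Why: Thermal cycloreversion of Meldrum's acid gives an acylketene that the hindered primary alcohol traps, giving the malonic half-ester without a coupling agent.

Step 15
Reactants: 19 malonic half-ester; 20 4-hydroxybenzaldehyde
Product: 21 (E)-p-coumarate tert-butyl ester
Conditions: pyridine, piperidine (0.1 equiv), 90 °C
Reagents that add atoms: none
Why: Knoevenagel–Doebner condensation (iminium-mediated condensation, then decarboxylative elimination) builds the p-coumarate with the free phenol and should give the (E) alkene under thermodynamic control.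

Step 16
Reactants: 21 (E)-p-coumarate tert-butyl ester
Product: 22 CNP0389065.1
Conditions: 85% aq. H3PO4, toluene, 40 °C
Reagents that add atoms: none
Why: Acidolysis of the tert-butyl ester by alkyl–oxygen cleavage with aqueous phosphoric acid is mild enough that the exocyclic alkene, the cinnamate ester and the phenol should survive.

Compound list
1 | (S)-citronellic acid, (3S)-3,7-dimethyloct-6-enoic acid | CC(C)=CCC[C@H](C)CC(=O)O | starting material
2 | tert-butyl (3S)-3,7-dimethyloct-6-enoate | CC(C)=CCC[C@H](C)CC(=O)OC(C)(C)C | intermediate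
3 | 4,4,5,5-tetramethyl-2-(prop-1-en-2-yl)-1,3,2-dioxaborolane | CC(=C)B1OC(C)(C)C(C)(C)O1 | starting material
4 | tert-butyl (3S,6Z)-3-methyl-7-(4,4,5,5-tetramethyl-1,3,2-dioxaborolan-2-yl)oct-6-enoate | CC1(C)OB(OC1(C)C)/C(C)=C/CC[C@H](C)CC(=O)OC(C)(C)C | intermediate
5 | 5,6-dihydro-2H-pyran-2-one | O=C1C=CCCO1 | starting material
6 | tert-butyl (3S,6E)-3-methyl-7-[(4R)-2-oxooxan-4-yl]oct-6-enoate | O=C1C[C@H](/C(C)=C/CC[C@H](C)CC(=O)OC(C)(C)C)CCO1 | intermediate
7 | tert-butyl (3S,6E)-7-[(3R,4R)-3-{[(4-methoxyphenyl)methoxy]methyl}-2-oxooxan-4-yl]-3-methyloct-6-enoate | O=C1[C@@H](COCc2ccc(OC)cc2)[C@H](/C(C)=C/CC[C@H](C)CC(=O)OC(C)(C)C)CCO1 | intermediate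
8 | tert-butyl (3S,6E)-7-[(3S,4S)-3-{[(4-methoxyphenyl)methoxy]methyl}-3-methyl-2-oxooxan-4-yl]-3-methyloct-6-enoate | O=C1[C@](C)(COCc2ccc(OC)cc2)[C@H](/C(C)=C/CC[C@H](C)CC(=O)OC(C)(C)C)CCO1 | intermediate
9 | tert-butyl (3S,6E,8S,9S)-8-(2-hydroxyethyl)-10-[methoxy(methyl)amino]-9-{[(4-methoxyphenyl)methoxy]methyl}-3,7,9-trimethyl-10-oxodec-6-enoate | CON(C)C(=O)[C@](C)(COCc1ccc(OC)cc1)[C@@H](CCO)/C(C)=C/CC[C@H](C)CC(=O)OC(C)(C)C | intermediate
10 | tert-butyl (3S,6E,8S,9S)-10-[methoxy(methyl)amino]-9-{[(4-methoxyphenyl)methoxy]methyl}-3,7,9-trimethyl-10-oxo-8-(2-oxoethyl)dec-6-enoate | CON(C)C(=O)[C@](C)(COCc1ccc(OC)cc1)[C@@H](CC=O)/C(C)=C/CC[C@H](C)CC(=O)OC(C)(C)C | intermediate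
11 | tert-butyl (3S,6E,8S,9S)-10-[methoxy(methyl)amino]-9-{[(4-methoxyphenyl)methoxy]methyl}-8-(3-methoxyprop-2-en-1-yl)-3,7,9-trimethyl-10-oxodec-6-enoate (enol ether E/Z mixture, E drawn) | CON(C)C(=O)[C@](C)(COCc1ccc(OC)cc1)[C@@H](C/C=C/OC)/C(C)=C/CC[C@H](C)CC(=O)OC(C)(C)C | intermediate
12 | tert-butyl (3S,6E,8S,9S)-9-{[(4-methoxyphenyl)methoxy]methyl}-8-(3-methoxyprop-2-en-1-yl)-3,7,9-trimethyl-10-oxododeca-6,11-dienoate (enol ether E/Z mixture, E drawn) | C=CC(=O)[C@](C)(COCc1ccc(OC)cc1)[C@@H](C/C=C/OC)/C(C)=C/CC[C@H](C)CC(=O)OC(C)(C)C | intermediate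
13 | tert-butyl (3S,6E,8S,9S)-9-{[(4-methoxyphenyl)methoxy]methyl}-3,7,9-trimethyl-10-oxo-8-(3-oxopropyl)dodeca-6,11-dienoate | C=CC(=O)[C@](C)(COCc1ccc(OC)cc1)[C@@H](CCC=O)/C(C)=C/CC[C@H](C)CC(=O)OC(C)(C)C | intermediate
14 | tert-butyl (3S)-5-[(1S,4aS,5S,8aR)-5-{[(4-methoxyphenyl)methoxy]methyl}-5,8a-dimethyl-2,6-dioxodecahydronaphthalen-1-yl]-3-methylpentanoate | O=C1CC[C@@H]2[C@@](C)(COCc3ccc(OC)cc3)C(=O)CC[C@@]2(C)[C@@H]1CC[C@H](C)CC(=O)OC(C)(C)C | intermediate
15 | tert-butyl (3S)-5-[(1R,4aS,5S,8aS)-5-{[(4-methoxyphenyl)methoxy]methyl}-5,8a-dimethyl-2-methylidene-6-oxodecahydronaphthalen-1-yl]-3-methylpentanoate | C=C1CC[C@@H]2[C@@](C)(COCc3ccc(OC)cc3)C(=O)CC[C@@]2(C)[C@@H]1CC[C@H](C)CC(=O)OC(C)(C)C | intermediate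
16 | tert-butyl (3S)-5-[(1R,4aS,5R,8aS)-5-{[(4-methoxyphenyl)methoxy]methyl}-5,8a-dimethyl-2-methylidene-6-[2-(4-methylbenzenesulfonyl)hydrazinylidene]decahydronaphthalen-1-yl]-3-methylpentanoate | C=C1CC[C@@H]2[C@@](C)(COCc3ccc(OC)cc3)C(=NNS(=O)(=O)c3ccc(C)cc3)CC[C@@]2(C)[C@@H]1CC[C@H](C)CC(=O)OC(C)(C)C | intermediate
17 | tert-butyl (3S)-5-[(1R,4aS,5S,8aS)-5-{[(4-methoxyphenyl)methoxy]methyl}-5,8a-dimethyl-2-methylidenedecahydronaphthalen-1-yl]-3-methylpentanoate | C=C1CC[C@@H]2[C@@](C)(COCc3ccc(OC)cc3)CCC[C@@]2(C)[C@@H]1CC[C@H](C)CC(=O)OC(C)(C)C | intermediate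
18 | tert-butyl (3S)-5-[(1R,4aS,5S,8aS)-5-(hydroxymethyl)-5,8a-dimethyl-2-methylidenedecahydronaphthalen-1-yl]-3-methylpentanoate | C=C1CC[C@@H]2[C@@](C)(CO)CCC[C@@]2(C)[C@@H]1CC[C@H](C)CC(=O)OC(C)(C)C | intermediate
19 | tert-butyl (3S)-5-[(1R,4aS,5S,8aS)-5-{[(carboxyacetyl)oxy]methyl}-5,8a-dimethyl-2-methylidenedecahydronaphthalen-1-yl]-3-methylpentanoate | C=C1CC[C@@H]2[C@@](C)(COC(=O)CC(=O)O)CCC[C@@]2(C)[C@@H]1CC[C@H](C)CC(=O)OC(C)(C)C | intermediate
20 | 4-hydroxybenzaldehyde | O=Cc1ccc(O)cc1 | starting material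
21 | tert-butyl (3S)-5-[(1R,4aS,5S,8aS)-5-({[(2E)-3-(4-hydroxyphenyl)prop-2-enoyl]oxy}methyl)-5,8a-dimethyl-2-methylidenedecahydronaphthalen-1-yl]-3-methylpentanoate | C=C1CC[C@@H]2[C@@](C)(COC(=O)/C=C/c3ccc(O)cc3)CCC[C@@]2(C)[C@@H]1CC[C@H](C)CC(=O)OC(C)(C)C | intermediate
22 | (3S)-5-[(1R,4aS,5S,8aS)-5-({[(2E)-3-(4-hydroxyphenyl)prop-2-enoyl]oxy}methyl)-5,8a-dimethyl-2-methylidenedecahydronaphthalen-1-yl]-3-methylpentanoic acid (CNP0389065.1) | C=C1CC[C@@H]2[C@@](C)(COC(=O)/C=C/c3ccc(O)cc3)CCC[C@@]2(C)[C@@H]1CC[C@H](C)CC(=O)O | target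

Total step count: 16. Longest linear sequence: 16 steps (steps 1 to 16 from 1; compounds 3, 5 and 20 enter as purchased materials).

Steps most likely to fail

Step 10. The cascade may fail by hydrogen transfer to the C10 radical before ring A closes, by radical addition of the thiol to the enone, or by ring closure from the wrong face (cis fusion). The fallback sets out from 13 and builds the two rings one after the other. Me2AlCl (CH2Cl2, −78 °C) should effect a type-two carbonyl-ene cyclisation in which C9 attacks the C8 aldehyde and a C20 hydrogen is transferred, giving the ring-B methylidenecyclohexanol F1. Fe(acac)3 with PhSiH3 (EtOH, 60 °C) then transfers a hydrogen atom to the exocyclic methylene, generating the same tertiary C10 radical without any thiol; its Giese closure on C1 gives the bicyclic hydroxy ketone F2. Dess–Martin oxidation of the C8 alcohol comes back to the route at 14. This fallback removes the thiol-related failures but not the facial-selectivity risk, since the ring A closure is the same radical step.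

Step 11. The methylenation may fail through insufficient discrimination between the C8 and C3 ketones (double olefination or competing enolisation). The fallback sets out from 14 and masks the less hindered carbonyl first. Ethane-1,2-dithiol with BF3·OEt2 should ketalise only C8, giving the spiro dithiolane F3. Its C3 ketone is condensed with TsNHNH2 to the tosylhydrazone F4 and reduced with catecholborane and NaOAc·3H2O to the C3-methylene dithiolane F5. MeI with CaCO3 in aqueous MeCN releases the 8-ketone F6, now the only carbonyl available to Ph3P=CH2, and the route is rejoined at 17.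

Step 5. The second alkylation may fail by β-elimination of the 4-methoxybenzyloxy group from the enolate of 7 (loss of the protecting group) or by incomplete facial selectivity. The fallback sets out from 6 and carries C18 as an alkoxide that cannot be expelled. LiN(SiMe3)2 and monomeric formaldehyde should give the trans hydroxymethyl lactone F7. Its alkoxide–enolate dianion (2.2 equiv LiN(SiMe3)2, then MeI) is methylated anti to the alkenyl group to give the quaternary hydroxymethyl lactone F8. 4-Methoxybenzyl trichloroacetimidate with catalytic La(OTf)3 then comes back to the route at 8.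

Further compounds
F1 | step 10 | tert-butyl (3S)-5-[(1S,3S)-6-hydroxy-3-[(2S)-1-[(4-methoxyphenyl)methoxy]-2-methyl-3-oxopent-4-en-2-yl]-2-methylidenecyclohexyl]-3-methylpentanoate (carbinol epimers) | C=CC(=O)[C@](C)(COCc1ccc(OC)cc1)[C@H]1CCC(O)[C@@H](CC[C@H](C)CC(=O)OC(C)(C)C)C1=C
F2 | step 10 | tert-butyl (3S)-5-[(1S,4aS,5S,8aR)-2-hydroxy-5-{[(4-methoxyphenyl)methoxy]methyl}-5,8a-dimethyl-6-oxodecahydronaphthalen-1-yl]-3-methylpentanoate (carbinol epimers) | OC1CC[C@@H]2[C@@](C)(COCc3ccc(OC)cc3)C(=O)CC[C@@]2(C)[C@@H]1CC[C@H](C)CC(=O)OC(C)(C)C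
F3 | step 11 | tert-butyl (3S)-3-methyl-5-[(1'S,4a'S,5'S,8a'R)-5'-{[(4-methoxyphenyl)methoxy]methyl}-5',8a'-dimethyl-6'-oxooctahydro-1'H-spiro[1,3-dithiolane-2,2'-naphthalen]-1'-yl]pentanoate | C12(SCCS1)CC[C@@H]3[C@@](C)(COCc4ccc(OC)cc4)C(=O)CC[C@@]3(C)[C@@H]2CC[C@H](C)CC(=O)OC(C)(C)C
F4 | step 11 | tert-butyl (3S)-3-methyl-5-[(1'S,4a'S,5'R,8a'R)-5'-{[(4-methoxyphenyl)methoxy]methyl}-5',8a'-dimethyl-6'-[2-(4-methylbenzenesulfonyl)hydrazinylidene]octahydro-1'H-spiro[1,3-dithiolane-2,2'-naphthalen]-1'-yl]pentanoate | C12(SCCS1)CC[C@@H]3[C@@](C)(COCc4ccc(OC)cc4)C(=NNS(=O)(=O)c4ccc(C)cc4)CC[C@@]3(C)[C@@H]2CC[C@H](C)CC(=O)OC(C)(C)C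
F5 | step 11 | tert-butyl (3S)-3-methyl-5-[(1'S,4a'S,5'S,8a'R)-5'-{[(4-methoxyphenyl)methoxy]methyl}-5',8a'-dimethyloctahydro-1'H-spiro[1,3-dithiolane-2,2'-naphthalen]-1'-yl]pentanoate | C12(SCCS1)CC[C@@H]3[C@@](C)(COCc4ccc(OC)cc4)CCC[C@@]3(C)[C@@H]2CC[C@H](C)CC(=O)OC(C)(C)C
F6 | step 11 | tert-butyl (3S)-5-[(1S,4aS,5S,8aR)-5-{[(4-methoxyphenyl)methoxy]methyl}-5,8a-dimethyl-2-oxodecahydronaphthalen-1-yl]-3-methylpentanoate | O=C1CC[C@@H]2[C@@](C)(COCc3ccc(OC)cc3)CCC[C@@]2(C)[C@@H]1CC[C@H](C)CC(=O)OC(C)(C)C
F7 | step 5 | tert-butyl (3S,6E)-7-[(3R,4R)-3-(hydroxymethyl)-2-oxooxan-4-yl]-3-methyloct-6-enoate | O=C1[C@@H](CO)[C@H](/C(C)=C/CC[C@H](C)CC(=O)OC(C)(C)C)CCO1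
F8 | step 5 | tert-butyl (3S,6E)-7-[(3S,4S)-3-(hydroxymethyl)-3-methyl-2-oxooxan-4-yl]-3-methyloct-6-enoate | O=C1[C@](C)(CO)[C@H](/C(C)=C/CC[C@H](C)CC(=O)OC(C)(C)C)CCO1
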